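**Retrosynthetic overview** (flavonoid numbering; MOM = methoxymethyl)

1. The last step is global cleavage of the three MOM ethers (3-O, 7-O, 4'-O) of a fully protected flavanonol.
2. Ring C (the pyranone) is cut at O1–C8a and C2–C3. This is a formal [4+2] of the C8a–C4a–C4–C3 unit of a 2-fluoroaryl MOM-oxymethyl ketone (as its Z-enol silane) with the C2=O1 unit of 4-(methoxymethoxy)benzaldehyde: a catalytic asymmetric Mukaiyama aldol followed in the same flask by a fluoride-relayed intramolecular SNAr.
3. Enabling feature: O1 sits on C8a of ring A, ortho to C4a, which carries the C4 ketone. A fluorine on C8a is therefore a vinylogous acyl fluoride (F–C8a=C4a–C4=O) open to ipso substitution. C3 is the oxygenated α-carbon of the same ketone and C2 is a carbinol carbon bearing ring B, so one aldol sets both stereocentres.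
4. Ring A piece: 5-fluororesorcinol bis-MOM ether, two successive directed ortho-lithiations (geranyl at C6 between the two OMOM groups, acyl at C4a between F and OMOM), then exchange of the MOM group ortho to the ketone for the 5-O-methyl group.
5. Ring order: rings A and B are bought as benzenes; ring C is the only ring made (step 9).

Key step: step 9

Assumption: the tin/diamine aldol is taken to follow the facial sense known for (Z)-α-alkoxy silyl enolates, so that the (S)-diamine delivers the enol silane to the Si face of the aldehyde; if the sense proves opposite, the (R)-diamine is used with no other change.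

Abbreviation: geranyl = (2E)-3,7-dimethylocta-2,6-dien-1-yl.

**Step 1**
Reactants: 1 5-fluorobenzene-1,3-diol (5-fluororesorcinol)
Product: 2 1-fluoro-3,5-bis(methoxymethoxy)benzene
Conditions: MOMCl (2.4 equiv), iPr2NEt (3 equiv), CH2Cl2, 0 °C → rt
Reagents that add atoms: chloromethyl methyl ether (MOMCl), COCCl
Why: Williamson-type O-alkylation of both phenols with the reactive α-chloro ether under amine base installs the two groups that later direct lithiation.

**Step 2**
Reactants: 2 1-fluoro-3,5-bis(methoxymethoxy)benzene; 3 geranyl bromide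
Product: 5 5-fluoro-2-geranyl-1,3-bis(methoxymethoxy)benzene, via aryllithium 4 (not isolated)
Conditions: n-BuLi (1.1 equiv), THF, −20 → 0 °C; CuBr·SMe2 (1.0 equiv), −78 °C; then 3, −78 °C → rt
Reagents that add atoms: none
Why: Directed ortho-metalation should take place at C2, the only position held between two lithium-coordinating OMOM groups, and the aryllithium (through its arylcopper) displaces bromide from geranyl bromide in an SN2 allylation that keeps the E-olefin geometry.

**Step 3**
Reactants: 6 methyl glycolate
Product: 7 methyl 2-(methoxymethoxy)acetate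
Conditions: MOMCl (1.3 equiv), iPr2NEt (1.6 equiv), CH2Cl2, 0 °C → rt
Reagents that add atoms: chloromethyl methyl ether (MOMCl), COCCl
Why: Williamson-type MOM protection of the primary alcohol under a non-nucleophilic amine base leaves the ester untouched.

**Step 4**
Reactants: 7 methyl 2-(methoxymethoxy)acetate
Product: 8 N-methoxy-N-methyl-2-(methoxymethoxy)acetamide
Conditions: MeNHOMe·HCl (1.5 equiv), iPrMgCl (3.0 equiv), THF, −20 °C
Reagents that add atoms: N,O-dimethylhydroxylamine hydrochloride, CNOC.Cl
Why: Weinreb amide formation by addition of the chloromagnesium amide of N,O-dimethylhydroxylamine to the ester is a standard aminolysis that spares the acetal.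

**Step 5**
Reactants: 5 5-fluoro-2-geranyl-1,3-bis(methoxymethoxy)benzene; 8 N-methoxy-N-methyl-2-(methoxymethoxy)acetamide
Product: 10 1-[6-fluoro-3-geranyl-2,4-bis(methoxymethoxy)phenyl]-2-(methoxymethoxy)ethan-1-one, via aryllithium 9 (not isolated)
Conditions: s-BuLi (1.1 equiv), TMEDA, THF, −78 °C; then 8, −78 → −40 °C; aq. NH4Cl
Reagents that add atoms: none
Why: Directed ortho-metalation at either of the two equivalent ring positions flanked by fluorine and OMOM (held at −78 °C so that LiF is not lost) is followed by a Weinreb ketone synthesis, whose chelated tetrahedral adduct prevents over-addition.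

**Step 6**
Reactants: 10 1-[6-fluoro-3-geranyl-2,4-bis(methoxymethoxy)phenyl]-2-(methoxymethoxy)ethan-1-one
Product: 11 1-[6-fluoro-3-geranyl-2-hydroxy-4-(methoxymethoxy)phenyl]-2-(methoxymethoxy)ethan-1-one
Conditions: HCl (1.25 M in MeOH, 1.5 equiv), MeOH/THF, 0 °C → rt, stopped at mono-cleavage
Reagents that add atoms: none
Why: Acid-catalysed acetal methanolysis should be fastest for the aryl MOM ether ortho to the ketone, whose cleavage is assisted by the carbonyl and gives a hydrogen-bonded phenol, while the para aryl and the alkyl MOM ethers react more slowly (chemoselective deprotection).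

**Step 7**
Reactants: 11 1-[6-fluoro-3-geranyl-2-hydroxy-4-(methoxymethoxy)phenyl]-2-(methoxymethoxy)ethan-1-one
Product: 12 1-[6-fluoro-3-geranyl-2-methoxy-4-(methoxymethoxy)phenyl]-2-(methoxymethoxy)ethan-1-one
Conditions: MeI (3 equiv), K2CO3 (2 equiv), DMF, rt
Reagents that add atoms: iodomethane, CI
Why: Williamson O-methylation of the single free phenol with carbonate base, which does not enolise the ketone to a useful extent, fixes the 5-O-methyl group.

**Step 8**
Reactants: 12 1-[6-fluoro-3-geranyl-2-methoxy-4-(methoxymethoxy)phenyl]-2-(methoxymethoxy)ethan-1-one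
Product: 14 {(Z)-1-[6-fluoro-3-geranyl-2-methoxy-4-(methoxymethoxy)phenyl]-2-(methoxymethoxy)ethenyl}oxy(trimethyl)silane, via lithium enolate 13 (not isolated)
Conditions: LiN(SiMe3)2 (1.1 equiv), THF, −78 °C; Me3SiCl (1.3 equiv), Et3N, −78 → 0 °C; pentane, filtration, used crude
Reagents that add atoms: chlorotrimethylsilane, C[Si](C)(C)Cl
Why: Kinetic deprotonation should give the lithium enolate with the enolate oxygen and the α-OMOM oxygen chelated to lithium (Z geometry), and O-silylation traps it as the Z-enol silane (silyl enol ether formation).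

**Step 9**
Reactants: 14 {(Z)-1-[6-fluoro-3-geranyl-2-methoxy-4-(methoxymethoxy)phenyl]-2-(methoxymethoxy)ethenyl}oxy(trimethyl)silane; 15 4-(methoxymethoxy)benzaldehyde
Product: 17 (2R,3R)-6-geranyl-5-methoxy-3,7-bis(methoxymethoxy)-2-[4-(methoxymethoxy)phenyl]-2,3-dihydro-4H-chromen-4-one, via silyl aldol adduct 16 (not isolated)
Conditions: Sn(OTf)2 (20 mol %), (S)-1-ethyl-2-(piperidin-1-ylmethyl)pyrrolidine (24 mol %), EtCN, −78 °C, slow addition of 14 and 15; then Bu4N[Ph3SiF2] (20 mol %), DMF, −78 °C → rt
Reagents that add atoms: none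
Why: Proposed new method: the diamine-bound divalent tin triflate activates aldehyde 15 and the Z-enol silane 14 adds through an open transition state in which the α-OMOM oxygen binds tin, which should give the anti adduct 16 with the trimethylsilyl group transferred to the new C2 oxygen; catalytic fluoride then turns the O–SiMe3 group into an alkoxide (or a pentacoordinate silicate) that attacks C8a, and loss of fluoride from the σ-adduct both closes ring C and regenerates the fluoride that desilylates the next molecule of 16, so that Me3SiF is the only stoichiometric by-product. The closest known reaction types are the tin triflate/chiral diamine Mukaiyama aldol of (Z)-α-alkoxy silyl enolates that gives anti-α,β-dioxygenated carbonyl compounds, the fluoride-catalysed SNAr of silyl ethers with activated aryl fluorides, and the base-mediated closure of chroman-4-ones from 2-fluoroaryl β-hydroxy ketones; new is their fusion on a ketone-derived enol silane so that C2–C3 and O1–C8a form in one flask. Ring C closes by a 6-endo-trig addition–elimination of O1 on the vinylogous acyl fluoride F–C8a=C4a–C4=O. Both stereocentres arise in the aldol event: C2 from Si-face attack on the aldehyde enforced by the chiral diamine on tin, C3 from the anti (chelate-directed) topology of the Z-enol silane, and no bond to C2 or C3 is broken in the ring closure, which should give the 2,3-trans diequatorial (2R,3R) product. The step needs ring closure to outrun retro-aldol cleavage and C3 enolisation, which the ortho-ketone activation of the C–F bond, the six-membered geometry and the fluoride-limited concentration of alkoxide are meant to secure; the choice between the two oxygens is secured by the MOM ether on the C3 oxygen, and ring A carries only one fluorine, so there is no regiochemical choice.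

**Step 10**
Reactants: 17 (2R,3R)-6-geranyl-5-methoxy-3,7-bis(methoxymethoxy)-2-[4-(methoxymethoxy)phenyl]-2,3-dihydro-4H-chromen-4-one
Product: 18 (2R,3R)-6-geranyl-3,7-dihydroxy-2-(4-hydroxyphenyl)-5-methoxy-2,3-dihydro-4H-chromen-4-one (target)
Conditions: Me3SiOTf (6 equiv), 2,2'-bipyridyl (9 equiv), CH2Cl2, 0 °C → rt; then H2O, rt
Reagents that add atoms: none
Why: Silyl triflate/2,2'-bipyridyl acetal exchange should turn the two aryl MOM ethers into aryl silyl ethers and the alkyl MOM ether into a pyridinium N,O-acetal, all of which hydrolyse on addition of water, a non-protic MOM cleavage that avoids Brønsted-acid cyclisation of the geranyl chain and breaks no bond at C2 or C3.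

**Compound list**

1 | 5-fluorobenzene-1,3-diol (5-fluororesorcinol) | Oc1cc(O)cc(F)c1 | starting material
2 | 1-fluoro-3,5-bis(methoxymethoxy)benzene | COCOc1cc(F)cc(OCOC)c1 | intermediate
3 | geranyl bromide, (2E)-1-bromo-3,7-dimethylocta-2,6-diene | BrC/C=C(\C)CCC=C(C)C | starting material
4 | [4-fluoro-2,6-bis(methoxymethoxy)phenyl]lithium | [Li]c1c(OCOC)cc(F)cc1OCOC | intermediate
5 | 2-[(2E)-3,7-dimethylocta-2,6-dien-1-yl]-5-fluoro-1,3-bis(methoxymethoxy)benzene | COCOc1cc(F)cc(OCOC)c1C/C=C(\C)CCC=C(C)C | intermediate
6 | methyl glycolate | COC(=O)CO | starting material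
7 | methyl 2-(methoxymethoxy)acetate | COCOCC(=O)OC | intermediate
8 | N-methoxy-N-methyl-2-(methoxymethoxy)acetamide | COCOCC(=O)N(C)OC | intermediate
9 | {3-[(2E)-3,7-dimethylocta-2,6-dien-1-yl]-6-fluoro-2,4-bis(methoxymethoxy)phenyl}lithium | [Li]c1c(F)cc(OCOC)c(C/C=C(\C)CCC=C(C)C)c1OCOC | intermediate
10 | 1-{3-[(2E)-3,7-dimethylocta-2,6-dien-1-yl]-6-fluoro-2,4-bis(methoxymethoxy)phenyl}-2-(methoxymethoxy)ethan-1-one | COCOCC(=O)c1c(F)cc(OCOC)c(C/C=C(\C)CCC=C(C)C)c1OCOC | intermediate
11 | 1-{3-[(2E)-3,7-dimethylocta-2,6-dien-1-yl]-6-fluoro-2-hydroxy-4-(methoxymethoxy)phenyl}-2-(methoxymethoxy)ethan-1-one | COCOCC(=O)c1c(F)cc(OCOC)c(C/C=C(\C)CCC=C(C)C)c1O | intermediate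
12 | 1-{3-[(2E)-3,7-dimethylocta-2,6-dien-1-yl]-6-fluoro-2-methoxy-4-(methoxymethoxy)phenyl}-2-(methoxymethoxy)ethan-1-one | COCOCC(=O)c1c(F)cc(OCOC)c(C/C=C(\C)CCC=C(C)C)c1OC | intermediate
13 | lithium (Z)-enolate of 12 | [Li]O/C(=C\OCOC)c1c(F)cc(OCOC)c(C/C=C(\C)CCC=C(C)C)c1OC | intermediate
14 | {(Z)-1-{3-[(2E)-3,7-dimethylocta-2,6-dien-1-yl]-6-fluoro-2-methoxy-4-(methoxymethoxy)phenyl}-2-(methoxymethoxy)ethenyl}oxy(trimethyl)silane | C[Si](C)(C)O/C(=C\OCOC)c1c(F)cc(OCOC)c(C/C=C(\C)CCC=C(C)C)c1OC | intermediate
15 | 4-(methoxymethoxy)benzaldehyde | COCOc1ccc(C=O)cc1 | starting material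
16 | (2R,3R)-1-{3-[(2E)-3,7-dimethylocta-2,6-dien-1-yl]-6-fluoro-2-methoxy-4-(methoxymethoxy)phenyl}-2-(methoxymethoxy)-3-[4-(methoxymethoxy)phenyl]-3-(trimethylsilyloxy)propan-1-one | COc1c(C/C=C(\C)CCC=C(C)C)c(OCOC)cc(F)c1C(=O)[C@H](OCOC)[C@@H](c1ccc(OCOC)cc1)O[Si](C)(C)C | intermediate
17 | (2R,3R)-6-[(2E)-3,7-dimethylocta-2,6-dien-1-yl]-5-methoxy-3,7-bis(methoxymethoxy)-2-[4-(methoxymethoxy)phenyl]-2,3-dihydro-4H-chromen-4-one | COc1c(C/C=C(\C)CCC=C(C)C)c(OCOC)cc2c1C(=O)[C@H](OCOC)[C@@H](c1ccc(OCOC)cc1)O2 | intermediate
18 | (2R,3R)-6-[(2E)-3,7-dimethylocta-2,6-dien-1-yl]-3,7-dihydroxy-2-(4-hydroxyphenyl)-5-methoxy-2,3-dihydro-4H-chromen-4-one | COc1c(C/C=C(\C)CCC=C(C)C)c(O)cc2c1C(=O)[C@H](O)[C@@H](c1ccc(O)cc1)O2 | target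

**Step count**

Total steps: 10. Longest linear sequence: 8 (steps 1, 2, 5, 6, 7, 8, 9, 10).

**Steps most likely to fail**

1. Step 9. The ketone-derived enol silane may add too slowly or with poor facial and anti/syn control, and at the alkoxide stage retro-aldol cleavage or C3 enolisation may erode the configuration before the C–O bond closes. The fallback uses known reaction types and separates the two bond formations; it sets out from 14 and 15 and comes back at 17. The aldol is run as a Lewis-base-catalysed Mukaiyama aldol (SiCl4, 5 mol % of the enantiomer of the binaphthyldiamine-derived bisphosphoramide that effects Si-face addition, iPr2NEt, CH2Cl2, −78 °C; aq. KF/NaHCO3 work-up), a type established for ketone enol silanes and α-alkoxy silyl enolates with aromatic aldehydes. The free anti aldol (2R,3R)-1-{3-[(2E)-3,7-dimethylocta-2,6-dien-1-yl]-6-fluoro-2-methoxy-4-(methoxymethoxy)phenyl}-3-hydroxy-2-(methoxymethoxy)-3-[4-(methoxymethoxy)phenyl]propan-1-one F1 is isolated and freed from its syn isomer by chromatography. It is then cyclised in a separate conventional intramolecular SNAr of the pre-formed potassium alkoxide (KN(SiMe3)2, THF/DMF, −78 → 0 °C) to give 17.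

2. Step 2. Lithiation may be misdirected to the position next to fluorine, followed by loss of LiF and aryne-derived by-products. The fallback fixes the position with a halogen; it sets out from 1 and comes back at 5. Iodination between the two hydroxyl groups (I2, NaHCO3, H2O, 0 °C) should give 5-fluoro-2-iodobenzene-1,3-diol F2. MOM protection (MOMCl, iPr2NEt, CH2Cl2) gives 5-fluoro-2-iodo-1,3-bis(methoxymethoxy)benzene F3. Iodine–lithium exchange (n-BuLi, THF, −78 °C) then gives aryllithium 4 regiospecifically, which is coupled with 3 exactly as in step 2 to give 5.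

3. Step 6. Discrimination between the two aryl MOM ethers may be poor, with over-cleavage before the ortho ether is fully consumed. The fallback replaces selective deprotection by exhaustive aryl deprotection and selective re-protection; it sets out from 10 and comes back at 11. Both aryl MOM ethers are methanolysed (HCl, MeOH, 40 °C; aryl acetals cleave faster than the alkyl one) to 1-{3-[(2E)-3,7-dimethylocta-2,6-dien-1-yl]-6-fluoro-2,4-dihydroxyphenyl}-2-(methoxymethoxy)ethan-1-one F4. The non-chelated para hydroxyl is then re-protected selectively (MOMCl 1.05 equiv, iPr2NEt, CH2Cl2, 0 °C), the ortho hydroxyl being held by its hydrogen bond to the ketone, to give 11.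

Further compounds
F1 | step 9 | (2R,3R)-1-{3-[(2E)-3,7-dimethylocta-2,6-dien-1-yl]-6-fluoro-2-methoxy-4-(methoxymethoxy)phenyl}-3-hydroxy-2-(methoxymethoxy)-3-[4-(methoxymethoxy)phenyl]propan-1-one | COc1c(C/C=C(\C)CCC=C(C)C)c(OCOC)cc(F)c1C(=O)[C@H](OCOC)[C@@H](c1ccc(OCOC)cc1)O
F2 | step 2 | 5-fluoro-2-iodobenzene-1,3-diol | Oc1cc(F)cc(O)c1I
F3 | step 2 | 5-fluoro-2-iodo-1,3-bis(methoxymethoxy)benzene | COCOc1cc(F)cc(OCOC)c1I
F4 | step 6 | 1-{3-[(2E)-3,7-dimethylocta-2,6-dien-1-yl]-6-fluoro-2,4-dihydroxyphenyl}-2-(methoxymethoxy)ethan-1-one | COCOCC(=O)c1c(F)cc(O)c(C/C=C(\C)CCC=C(C)C)c1O
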